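**Plan**

1. Retrosynthesis: the quinone is unmasked from a 1,4-dimethoxynaphthalene and the saturated chain comes from tetraene 24 by one hydrogenation. Tetraene 24 is cut at C13'–C14' (allylic sp3–sp3 union) and, in the same operation, at the cyclopentane bond C1–C5 (C1 bears the chain, C3 the 6-methylheptan-2-yl group, C5 is the ring CH2 beside C1 and remote from C3).
2. Enabling feature: C1 and C3 are 1,3-related on the five-membered ring, so opening C1–C5 leaves a hex-5-enyl chain C5–C4–C3(side chain)–C2–C1=C14' with the branched group on its third carbon. A carbanion at C5 closes 5-exo onto C1 through a chair, and the new C14'–metal bond is used at once for the union.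
3. Forward order: right half 11 from (R)-citronellic acid (auxiliary allylation, one-carbon homologation); left half 20 from (2E,6E)-farnesyl acetate used end for end (terminal allylic oxidation, benzylic coupling to the naphthalene); ring closure with union (step 13); hydrogenation; oxidation to the quinone.
4. Stereochemistry: side-chain C2 comes from (R)-citronellic acid, ring C3 from the oxazolidinone auxiliary, and ring C1 from C3 in the cyclisation (cis). C3', C7' and C11' come from the E geometry of the farnesyl alkenes and one enantiomer of an iridium P,N catalyst.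

Key step: step 13

Remark: chain carbons are numbered C1'–C14' from the naphthalene and ring carbons as above. The CIP label of ring C1 reads S in 24 and R elsewhere, and that of C7' changes in F4 and F5, only because neighbouring unsaturation or heteroatoms change priorities, not geometry.

**Route**

Step 1
Reactants: 1 (3R)-3,7-dimethyloct-6-enoic acid [(R)-citronellic acid]; 2 (4S)-4-benzyl-1,3-oxazolidin-2-one
Product: 4 (4S)-4-benzyl-3-[(3R)-3,7-dimethyloct-6-enoyl]-1,3-oxazolidin-2-one, via mixed pivalic anhydride 3 (not isolated)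
Conditions: PivCl, Et3N, THF, −20 °C; then 2, LiCl, −20 °C to rt
Reagents that add atoms: none
Why: Mixed-anhydride N-acylation of the oxazolidinone installs the Evans auxiliary under conditions that cannot touch the non-enolisable C3 methyl centre.

Step 2
Reactants: 4 (4S)-4-benzyl-3-[(3R)-3,7-dimethyloct-6-enoyl]-1,3-oxazolidin-2-one
Product: 6 (4S)-4-benzyl-3-[(2S,3R)-3,7-dimethyl-2-(prop-2-en-1-yl)oct-6-enoyl]-1,3-oxazolidin-2-one, via sodium Z-enolate 5 (not isolated)
Conditions: NaN(SiMe3)2, THF, −78 °C; allyl iodide, −78 to −40 °C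
Reagents that add atoms: allyl iodide, C=CCI
Why: Evans asymmetric alkylation; the chelated Z-enolate is allylated on the face opposite the benzyl group, which should set the acyl C2 (future ring C3) as S under auxiliary control regardless of the neighbouring methyl centre.

Step 3
Reactants: 6 (4S)-4-benzyl-3-[(2S,3R)-3,7-dimethyl-2-(prop-2-en-1-yl)oct-6-enoyl]-1,3-oxazolidin-2-one
Product: 7 (2S,3R)-3,7-dimethyl-2-(prop-2-en-1-yl)oct-6-en-1-ol
Conditions: LiBH4, Et2O, H2O (1 equiv), 0 °C
Reagents that add atoms: none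
Why: Reductive cleavage of the imide by borohydride gives the primary alcohol and returns the auxiliary without exposing an epimerisable centre.

Step 4
Reactants: 7 (2S,3R)-3,7-dimethyl-2-(prop-2-en-1-yl)oct-6-en-1-ol
Product: 8 (4S,5R)-4-(iodomethyl)-5,9-dimethyldeca-1,8-diene
Conditions: I2, PPh3, imidazole, CH2Cl2, 0 °C to rt
Reagents that add atoms: iodine, [I][I]
Why: Appel-type iodination displaces the activated primary hydroxyl by SN2 at a CH2 group, so neither stereocentre is involved.

Step 5
Reactants: 8 (4S,5R)-4-(iodomethyl)-5,9-dimethyldeca-1,8-diene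
Product: 10 (3R,4R)-4,8-dimethyl-3-(prop-2-en-1-yl)non-7-en-1-ol, via alkyllithium 9 (not isolated)
Conditions: t-BuLi (2.1 equiv), Et2O/pentane, −78 °C; monomeric CH2O (cracked paraformaldehyde), −78 °C to rt
Reagents that add atoms: formaldehyde, C=O
Why: Iodine–lithium exchange gives a primary alkyllithium that has only an unfavourable four-membered closure open to it and is hydroxymethylated by formaldehyde, a one-carbon homologation that supplies ring C5.

Step 6
Reactants: 10 (3R,4R)-4,8-dimethyl-3-(prop-2-en-1-yl)non-7-en-1-ol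
Product: 11 (4R,5R)-4-(2-iodoethyl)-5,9-dimethyldeca-1,8-diene
Conditions: I2, PPh3, imidazole, CH2Cl2, 0 °C to rt
Reagents that add atoms: iodine, [I][I]
Why: Appel-type iodination of an unhindered primary alcohol gives the hex-5-enyl iodide needed for the ring closure.

Step 7
Reactants: 12 (2E,6E)-3,7,11-trimethyldodeca-2,6,10-trien-1-yl acetate [(2E,6E)-farnesyl acetate]
Product: 13 (2E,6E,10E)-12-hydroxy-3,7,11-trimethyldodeca-2,6,10-trien-1-yl acetate
Conditions: SeO2 (cat.), t-BuOOH, salicylic acid (cat.), CH2Cl2, 0 °C to rt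
Reagents that add atoms: selenium dioxide, O=[Se]=O; tert-butyl hydroperoxide, CC(C)(C)OO
Why: Selenium dioxide allylic oxidation (ene reaction, then [2,3]-sigmatropic shift) selects the E-methyl of the terminal, most electron-rich and least hindered alkene and keeps the E geometry.

Step 8
Reactants: 13 (2E,6E,10E)-12-hydroxy-3,7,11-trimethyldodeca-2,6,10-trien-1-yl acetate
Product: 14 (2E,6E,10E)-12-bromo-3,7,11-trimethyldodeca-2,6,10-trien-1-yl acetate
Conditions: CBr4, PPh3, CH2Cl2, −20 °C
Reagents that add atoms: tetrabromomethane, BrC(Br)(Br)Br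
Why: Appel bromination converts the primary allylic alcohol to the bromide at low temperature without allylic transposition.

Step 9
Reactants: 15 1,4-dimethoxy-2-methylnaphthalene
Product: 16 2-(chloromethyl)-1,4-dimethoxy-3-methylnaphthalene
Conditions: paraformaldehyde, conc. HCl, AcOH, 60 °C
Reagents that add atoms: formaldehyde, C=O; hydrogen chloride, Cl
Why: Blanc chloromethylation is directed to C3, the only unsubstituted position of the doubly methoxy-activated ring.

Step 10
Reactants: 16 2-(chloromethyl)-1,4-dimethoxy-3-methylnaphthalene; 14 (2E,6E,10E)-12-bromo-3,7,11-trimethyldodeca-2,6,10-trien-1-yl acetate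
Product: 18 (2E,6E,10E)-13-(1,4-dimethoxy-3-methylnaphthalen-2-yl)-3,7,11-trimethyltrideca-2,6,10-trien-1-yl acetate, via benzylic Grignard reagent 17 (not isolated)
Conditions: Mg turnings, 2-MeTHF, 0 °C (slow addition of 16); then 14, Li2CuCl4 (3 mol%), THF, −78 to −30 °C
Reagents that add atoms: none
Why: Kochi-type copper-catalysed Grignard coupling should displace the allylic bromide much faster than it touches the allylic acetate, at the primary carbon because the γ-carbon is fully substituted, with the E-alkene kept.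

Step 11
Reactants: 18 (2E,6E,10E)-13-(1,4-dimethoxy-3-methylnaphthalen-2-yl)-3,7,11-trimethyltrideca-2,6,10-trien-1-yl acetate
Product: 19 (2E,6E,10E)-13-(1,4-dimethoxy-3-methylnaphthalen-2-yl)-3,7,11-trimethyltrideca-2,6,10-trien-1-ol
Conditions: K2CO3 (cat.), MeOH, rt
Reagents that add atoms: none
Why: Base-catalysed transesterification removes the acetate without affecting the alkenes or the aryl ethers.

Step 12
Reactants: 19 (2E,6E,10E)-13-(1,4-dimethoxy-3-methylnaphthalen-2-yl)-3,7,11-trimethyltrideca-2,6,10-trien-1-ol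
Product: 20 2-[(3E,7E,11E)-13-bromo-3,7,11-trimethyltrideca-3,7,11-trien-1-yl]-1,4-dimethoxy-3-methylnaphthalene
Conditions: CBr4, PPh3, CH2Cl2, −30 °C; used without storage
Reagents that add atoms: tetrabromomethane, BrC(Br)(Br)Br
Why: Appel bromination of the primary allylic alcohol gives the prenyl-type bromide with the E geometry intact.

Step 13
Reactants: 11 (4R,5R)-4-(2-iodoethyl)-5,9-dimethyldeca-1,8-diene; 20 2-[(3E,7E,11E)-13-bromo-3,7,11-trimethyltrideca-3,7,11-trien-1-yl]-1,4-dimethoxy-3-methylnaphthalene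
Product: 24 1,4-dimethoxy-2-methyl-3-[(3E,7E,11E)-3,7,11-trimethyl-14-{(1S,3S)-3-[(2R)-6-methylhept-5-en-2-yl]cyclopentyl}tetradeca-3,7,11-trien-1-yl]naphthalene, via hexenyllithium 21 (not isolated), via cyclopentylmethyllithium 22 (not isolated), via cyclopentylmethylmagnesium bromide 23 (not isolated)
Conditions: 11 (1.4 equiv), t-BuLi (2.1 equiv per 11), pentane/Et2O (3:2), −78 °C; TMEDA, warm to rt, 1 h; −78 °C, MgBr2·OEt2, THF; then 20 (1.0 equiv), Li2CuCl4 (5 mol%), −78 to 0 °C
Reagents that add atoms: none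
Why: Iodine–lithium exchange gives hex-5-enyllithium 21, whose C–Li bond adds syn across the terminal alkene on warming (intramolecular carbolithiation) to form the ring bond C5–C1 and the primary organolithium 22; transmetalation to magnesium and Li2CuCl4-catalysed substitution of allylic bromide 20 then forge C13'–C14' in the same flask. The closest known reaction type is the anionic cyclisation of hex-5-enyllithiums with electrophilic trapping, joined here to a Kochi-type copper-catalysed Grignard allylation. The cyclopentane closes in the 5-exo-trig mode. The new stereocentre (ring C1) is controlled by ring C3: in the chair-like four-centre transition state with lithium bound to the alkene, the branched side chain on the third carbon of the hexenyl chain sits pseudoequatorial, which should give the cis-1,3 ring (1R,3S in 22). The step needs 5-exo over 6-endo closure (inherent to this carbolithiation), no attack on the remote trisubstituted alkene (unactivated, reachable only through a seven-membered closure), and α over γ substitution with retention of the E-alkene in the allylation (the γ-carbon is fully substituted and cuprate-type conditions in THF favour direct displacement).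

Step 14
Reactants: 24 1,4-dimethoxy-2-methyl-3-[(3E,7E,11E)-3,7,11-trimethyl-14-{(1S,3S)-3-[(2R)-6-methylhept-5-en-2-yl]cyclopentyl}tetradeca-3,7,11-trien-1-yl]naphthalene
Product: 25 1,4-dimethoxy-2-methyl-3-[(3S,7S,11R)-3,7,11-trimethyl-14-{(1R,3S)-3-[(2R)-6-methylheptan-2-yl]cyclopentyl}tetradecyl]naphthalene
Conditions: [Ir(cod)(L)][B(C6H3(CF3)2)4] (2 mol%; L = one enantiomer of 2-phenyl-8-(di-o-tolylphosphinooxy)-5,6,7,8-tetrahydroquinoline), H2 (50 bar), CH2Cl2, rt
Reagents that add atoms: none
Why: Iridium-catalysed asymmetric hydrogenation of unfunctionalised trisubstituted alkenes; the three chain alkenes are the same E-configured CH2–C(CH3)=CH–CH2 unit, so one ligand enantiomer should add hydrogen to the same local face of each and give 3'S,7'S,11'R (the enantiomer needed is the one that turns the 6E-alkene of (2E,6E)-farnesol into a 7R centre, since the prenyl units of 24 point the other way), while the isopropylidene group is reduced without stereochemical consequence.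

Step 15
Reactants: 25 1,4-dimethoxy-2-methyl-3-[(3S,7S,11R)-3,7,11-trimethyl-14-{(1R,3S)-3-[(2R)-6-methylheptan-2-yl]cyclopentyl}tetradecyl]naphthalene
Product: 26 2-methyl-3-[(3S,7S,11R)-3,7,11-trimethyl-14-{(1R,3S)-3-[(2R)-6-methylheptan-2-yl]cyclopentyl}tetradecyl]naphthalene-1,4-dione (target)
Conditions: (NH4)2Ce(NO3)6 (2.5 equiv), MeCN/H2O (3:1), 0 °C
Reagents that add atoms: water, O
Why: Oxidative demethylation of the hydroquinone dimethyl ether by ceric ammonium nitrate gives the 1,4-quinone (carbonyl oxygens taken from water, methanol released) and leaves the saturated chain and all six stereocentres untouched.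

**Compound list**

1 | (3R)-3,7-dimethyloct-6-enoic acid | OC(=O)C[C@H](C)CCC=C(C)C | starting material
2 | (4S)-4-benzyl-1,3-oxazolidin-2-one | O=C1N[C@@H](Cc2ccccc2)CO1 | starting material (auxiliary)
3 | (3R)-3,7-dimethyloct-6-enoic pivalic anhydride | CC(C)(C)C(=O)OC(=O)C[C@H](C)CCC=C(C)C | intermediate (not isolated)
4 | (4S)-4-benzyl-3-[(3R)-3,7-dimethyloct-6-enoyl]-1,3-oxazolidin-2-one | O=C(C[C@H](C)CCC=C(C)C)N1[C@@H](Cc2ccccc2)COC1=O | intermediate
5 | sodium Z-enolate of 4 | [Na]O/C(=C\[C@H](C)CCC=C(C)C)N1[C@@H](Cc2ccccc2)COC1=O | intermediate (not isolated)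
6 | (4S)-4-benzyl-3-[(2S,3R)-3,7-dimethyl-2-(prop-2-en-1-yl)oct-6-enoyl]-1,3-oxazolidin-2-one | C=CC[C@H](C(=O)N1[C@@H](Cc2ccccc2)COC1=O)[C@H](C)CCC=C(C)C | intermediate
7 | (2S,3R)-3,7-dimethyl-2-(prop-2-en-1-yl)oct-6-en-1-ol | C=CC[C@H](CO)[C@H](C)CCC=C(C)C | intermediate
8 | (4S,5R)-4-(iodomethyl)-5,9-dimethyldeca-1,8-diene | C=CC[C@H](CI)[C@H](C)CCC=C(C)C | intermediate
9 | [(2S,3R)-3,7-dimethyl-2-(prop-2-en-1-yl)oct-6-en-1-yl]lithium | C=CC[C@H](C[Li])[C@H](C)CCC=C(C)C | intermediate (not isolated)
10 | (3R,4R)-4,8-dimethyl-3-(prop-2-en-1-yl)non-7-en-1-ol | C=CC[C@H](CCO)[C@H](C)CCC=C(C)C | intermediate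
11 | (4R,5R)-4-(2-iodoethyl)-5,9-dimethyldeca-1,8-diene | C=CC[C@H](CCI)[C@H](C)CCC=C(C)C | intermediate
12 | (2E,6E)-3,7,11-trimethyldodeca-2,6,10-trien-1-yl acetate | CC(=O)OC/C=C(\C)CC/C=C(\C)CCC=C(C)C | starting material
13 | (2E,6E,10E)-12-hydroxy-3,7,11-trimethyldodeca-2,6,10-trien-1-yl acetate | CC(=O)OC/C=C(\C)CC/C=C(\C)CC/C=C(\C)CO | intermediate
14 | (2E,6E,10E)-12-bromo-3,7,11-trimethyldodeca-2,6,10-trien-1-yl acetate | CC(=O)OC/C=C(\C)CC/C=C(\C)CC/C=C(\C)CBr | intermediate
15 | 1,4-dimethoxy-2-methylnaphthalene | COc1cc(C)c(OC)c2ccccc12 | starting material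
16 | 2-(chloromethyl)-1,4-dimethoxy-3-methylnaphthalene | COc1c(CCl)c(C)c(OC)c2ccccc12 | intermediate
17 | [(1,4-dimethoxy-3-methylnaphthalen-2-yl)methyl]magnesium chloride | COc1c(C[Mg]Cl)c(C)c(OC)c2ccccc12 | intermediate (not isolated)
18 | (2E,6E,10E)-13-(1,4-dimethoxy-3-methylnaphthalen-2-yl)-3,7,11-trimethyltrideca-2,6,10-trien-1-yl acetate | CC(=O)OC/C=C(\C)CC/C=C(\C)CC/C=C(\C)CCc1c(C)c(OC)c2ccccc2c1OC | intermediate
19 | (2E,6E,10E)-13-(1,4-dimethoxy-3-methylnaphthalen-2-yl)-3,7,11-trimethyltrideca-2,6,10-trien-1-ol | OC/C=C(\C)CC/C=C(\C)CC/C=C(\C)CCc1c(C)c(OC)c2ccccc2c1OC | intermediate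
20 | 2-[(3E,7E,11E)-13-bromo-3,7,11-trimethyltrideca-3,7,11-trien-1-yl]-1,4-dimethoxy-3-methylnaphthalene | BrC/C=C(\C)CC/C=C(\C)CC/C=C(\C)CCc1c(C)c(OC)c2ccccc2c1OC | intermediate
21 | [(3S,4R)-4,8-dimethyl-3-(prop-2-en-1-yl)non-7-en-1-yl]lithium | C=CC[C@H](CC[Li])[C@H](C)CCC=C(C)C | intermediate (not isolated)
22 | ({(1R,3S)-3-[(2R)-6-methylhept-5-en-2-yl]cyclopentyl}methyl)lithium | [Li]C[C@@H]1CC[C@H]([C@H](C)CCC=C(C)C)C1 | intermediate (not isolated)
23 | ({(1R,3S)-3-[(2R)-6-methylhept-5-en-2-yl]cyclopentyl}methyl)magnesium bromide | Br[Mg]C[C@@H]1CC[C@H]([C@H](C)CCC=C(C)C)C1 | intermediate (not isolated)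
24 | 1,4-dimethoxy-2-methyl-3-[(3E,7E,11E)-3,7,11-trimethyl-14-{(1S,3S)-3-[(2R)-6-methylhept-5-en-2-yl]cyclopentyl}tetradeca-3,7,11-trien-1-yl]naphthalene | COc1c(C)c(CC/C(C)=C/CC/C(C)=C/CC/C(C)=C/CC[C@@H]3CC[C@H]([C@H](C)CCC=C(C)C)C3)c(OC)c2ccccc12 | intermediate
25 | 1,4-dimethoxy-2-methyl-3-[(3S,7S,11R)-3,7,11-trimethyl-14-{(1R,3S)-3-[(2R)-6-methylheptan-2-yl]cyclopentyl}tetradecyl]naphthalene | COc1c(C)c(CC[C@@H](C)CCC[C@@H](C)CCC[C@@H](C)CCC[C@@H]3CC[C@H]([C@H](C)CCCC(C)C)C3)c(OC)c2ccccc12 | intermediate
26 | 2-methyl-3-[(3S,7S,11R)-3,7,11-trimethyl-14-{(1R,3S)-3-[(2R)-6-methylheptan-2-yl]cyclopentyl}tetradecyl]naphthalene-1,4-dione | CC1=C(CC[C@@H](C)CCC[C@@H](C)CCC[C@@H](C)CCC[C@@H]2CC[C@H]([C@H](C)CCCC(C)C)C2)C(=O)c2ccccc2C1=O | target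

**Count and risks**

Total step count: 15. Longest linear sequence: 9 (steps 1–6, 13, 14, 15).

Steps most likely to fail:

Step 13. The one-pot sequence may leak at three places: protonation of the organolithium before ring closure (open-chain alkene), incomplete cis/trans discrimination in the carbolithiation, and γ-attack, allylic transposition or homocoupling in the copper-catalysed union. The fallback sets out from 11 and 20 and comes back at 24. The ring is closed by a radical chain instead: iodine-atom-transfer 5-exo cyclisation of 11 (hexabutylditin (cat.), hν, benzene, 80 °C) should give the isolable, cis-configured (1R,3S)-1-(iodomethyl)-3-[(2R)-6-methylhept-5-en-2-yl]cyclopentane F1. The union is then made with reversed polarity: 20 and sodium benzenesulfinate (DMF, rt) give 2-[(3E,7E,11E)-13-(benzenesulfonyl)-3,7,11-trimethyltrideca-3,7,11-trien-1-yl]-1,4-dimethoxy-3-methylnaphthalene F2. Its lithio derivative (n-BuLi, THF/DMPU, −78 °C) is alkylated at the sulfone-bearing carbon by F1 to give the C13'-benzenesulfonyl derivative of 24 F3 (both C13' epimers). Palladium-catalysed hydride desulfonylation (PdCl2(dppp), LiBHEt3, THF, 0 °C) returns 24.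

Step 14. Conversion or facial control may be incomplete at one of the three chain alkenes of a C43 tetraene that also carries a coordinating dimethoxyarene and a ring next to the C11'=C12' alkene, and the resulting epimers could not be separated. The fallback sets out from 19 and comes back at 25. The stereo-defining reduction is moved to the free-standing left half: 19 is hydrogenated with the same class of iridium P,N catalyst, at a stage where the alkene nearest the future ring is an allylic alcohol. This gives (3R,7R,11S)-13-(1,4-dimethoxy-3-methylnaphthalen-2-yl)-3,7,11-trimethyltridecan-1-ol F4, whose stereochemical purity can be assayed on its MTPA esters before any right-half material is committed. This relocates and exposes the problem rather than removing it: if F4 is not uniform, the stereotriad would have to be assembled from chiral-pool units instead, a considerably longer route not detailed here. CBr4/PPh3 converts F4 to 2-[(3S,7R,11R)-13-bromo-3,7,11-trimethyltridecyl]-1,4-dimethoxy-3-methylnaphthalene F5. F5 is joined to Grignard reagent 23 (made from 11 as in step 13) by Li2CuCl4-catalysed sp3–sp3 coupling to give 1,4-dimethoxy-2-methyl-3-[(3S,7S,11R)-3,7,11-trimethyl-14-{(1R,3S)-3-[(2R)-6-methylhept-5-en-2-yl]cyclopentyl}tetradecyl]naphthalene F6. Hydrogenation of the remaining side-chain alkene (H2, Pd/C, EtOAc) gives 25.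

Step 10. The electron-rich benzylic chloride may dimerise (Wurtz-type) while the Grignard reagent forms, and the reagent may attack the acetate or substitute at the γ-carbon. The fallback sets out from 16 and 14 and comes back at 19. The benzylic nucleophile is tamed as a sulfone: 16 and sodium benzenesulfinate (DMF, rt) give 2-[(benzenesulfonyl)methyl]-1,4-dimethoxy-3-methylnaphthalene F7. Its sodium derivative (NaN(SiMe3)2, THF, −78 °C) is alkylated by 14 at the primary allylic carbon to give (2E,6E,10E)-13-(benzenesulfonyl)-13-(1,4-dimethoxy-3-methylnaphthalen-2-yl)-3,7,11-trimethyltrideca-2,6,10-trien-1-yl acetate F8. Magnesium in methanol removes the benzylic sulfonyl group and the acetate in one operation to give 19.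

Further compounds
F1 | step 13 | (1R,3S)-1-(iodomethyl)-3-[(2R)-6-methylhept-5-en-2-yl]cyclopentane | IC[C@@H]1CC[C@H]([C@H](C)CCC=C(C)C)C1
F2 | step 13 | 2-[(3E,7E,11E)-13-(benzenesulfonyl)-3,7,11-trimethyltrideca-3,7,11-trien-1-yl]-1,4-dimethoxy-3-methylnaphthalene | O=S(=O)(C/C=C(\C)CC/C=C(\C)CC/C=C(\C)CCc1c(C)c(OC)c2ccccc2c1OC)c1ccccc1
F3 | step 13 | C13'-benzenesulfonyl derivative of 24 (both C13' epimers) | COc1c(C)c(CC/C(C)=C/CC/C(C)=C/CC/C(C)=C/C(C[C@@H]3CC[C@H]([C@H](C)CCC=C(C)C)C3)S(=O)(=O)c3ccccc3)c(OC)c2ccccc12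
F4 | step 14 | (3R,7R,11S)-13-(1,4-dimethoxy-3-methylnaphthalen-2-yl)-3,7,11-trimethyltridecan-1-ol | OCC[C@H](C)CCC[C@H](C)CCC[C@H](C)CCc1c(C)c(OC)c2ccccc2c1OC
F5 | step 14 | 2-[(3S,7R,11R)-13-bromo-3,7,11-trimethyltridecyl]-1,4-dimethoxy-3-methylnaphthalene | BrCC[C@H](C)CCC[C@H](C)CCC[C@H](C)CCc1c(C)c(OC)c2ccccc2c1OC
F6 | step 14 | 1,4-dimethoxy-2-methyl-3-[(3S,7S,11R)-3,7,11-trimethyl-14-{(1R,3S)-3-[(2R)-6-methylhept-5-en-2-yl]cyclopentyl}tetradecyl]naphthalene | COc1c(C)c(CC[C@@H](C)CCC[C@@H](C)CCC[C@@H](C)CCC[C@@H]3CC[C@H]([C@H](C)CCC=C(C)C)C3)c(OC)c2ccccc12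
F7 | step 10 | 2-[(benzenesulfonyl)methyl]-1,4-dimethoxy-3-methylnaphthalene | COc1c(CS(=O)(=O)c3ccccc3)c(C)c(OC)c2ccccc12
F8 | step 10 | (2E,6E,10E)-13-(benzenesulfonyl)-13-(1,4-dimethoxy-3-methylnaphthalen-2-yl)-3,7,11-trimethyltrideca-2,6,10-trien-1-yl acetate | CC(=O)OC/C=C(\C)CC/C=C(\C)CC/C=C(\C)CC(c1c(C)c(OC)c2ccccc2c1OC)S(=O)(=O)c1ccccc1
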